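1. Free monomer could not simply have passed into chains in the north flask: by 3.00 min it had lost 56.1%, while the chains held 12.4%.

| setting | north | flask |
|---|---|---|
| free monomer | 3 M | 3.0 M |
| protic impurity | 1.5 M | 1.50 M |
| initiator | 15 mM | 15 mM |
| remark | the very flask that is asked about, followed so far |  |
| time |  | 10 min |

north run (percent of the free monomer charged)

| time / min | monomer in chains / % | free monomer / % |
|---|---|---|
| 0.250 | 0 | 87.2 |
| 0.333 | 0 | 85.5 |
| 0.500 | 1.5 | 79.0 |
| 0.833 | 3.1 | 71.3 |
| 1.33 | 6.4 | 59.5 |
| 2.00 | 8.4 | 50.6 |
| 3.00 | 12.4 | 43.9 |

(readings scatter by 1 percentage point)

1. average number of monomer units in a chain (chains begun, living or dead) at 10 min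
2. part of the free monomer that has reacted at 10 min

- the average divides the monomer in chains by the number of chains begun, living and dead together
- the analysis behind the earlier runs scatters by 1 percentage point, standard deviation
- what may be going on: free monomer + living end -> monomer in chains + living end; free monomer + initiator -> living end + monomer in chains; monomer in chains + living end -> free monomer + living end; initiator -> spent initiator; protic impurity + free monomer -> quenched substrate
- the earlier runs do not show the number of chains; that part of a forecast is a guess

2. Each protic impurity takes one free monomer, so this limiting reagent of the quenching can claim half of the charge. I called the share it cannot claim, one minus impurity over monomer as charged, the room: 50.0%. Free monomer plus monomer in chains should run down to it.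

3. The curve started steeply: up to the first reading at 0.250 min, free monomer fell on average at 0.512 min⁻¹ of its charge, and the chains then read 0%. At 3.00 min the sum stood 6.3 percentage points above the room, so I put the knee there.

4. From 1.33 min to 3.00 min, the chains gained 0.0695 min⁻¹ of the free monomer present. The reading of free monomer at 3.00 min was 43.9%, but I booked the quenching still to come as done at once, which put my starting level for free monomer beyond the knee at the room less the chains, 37.6%. Holding that level to 10 min gave 19.3%. Going round once more with the mean level gave 23.8%. So I reckoned 76.2% reacted, with the chains at 26.2%, past the free monomer.

5. The forecast said 100 monomer units in a chain and 78% of the free monomer reacted, above my conversion, and of the first figure it said: “The chain count is a guess”.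

    free monomer + living end → monomer in chains + living end, rate k1*[living end]*[free monomer] (k = 0.240 M⁻¹ s⁻¹)
    free monomer + initiator → living end + monomer in chains (k = 0.00683 M⁻¹ s⁻¹)
    monomer in chains + living end → free monomer + living end, rate k3*[living end] as long as [monomer in chains] is above zero (k = 0.0941 s⁻¹)
    initiator → spent initiator (k = 0.0122 s⁻¹)
    protic impurity + free monomer → quenched substrate (k = 0.00611 M⁻¹ s⁻¹)

The north flask gave 99.3 monomer units in a chain and 77.6% of the free monomer reacted. At 10.0 min it held 49.3% quenched substrate, with 1.31% of the protic impurity's own charge left. Its free monomer and monomer in chains, 22.4% and 28.3%, made 50.7%, level with the room. The neighbour flask with 0.90 M of protic impurity has a room of 70.0%, and at 10.0 min it held 28.9% free monomer and 41.3% monomer in chains, together 70.2%.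

The runs were generated by integration for an exercise; scatter was added.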